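The data were generated by integration for an exercise, and the scatter is random.

On paper, Wednesday's flask holds more substrate (0.30 M) than coupling partner (0.238 M), so the partner looks like the limiting reagent and product seems bound to reach 0.238 M; the pitfall is that a ceiling carries no time.

| flask | substrate | coupling partner | remark | time |
|---|---|---|---|---|
| north-west | 0.30 M | 0.16 M | run made earlier |  |
| north | 0.30 M | 0.48 M | run made earlier |  |
| Wednesday's | 0.30 M | 0.238 M |  | 5.0 min |
| Friday's | 1.0 M | 0.238 M |  | 5.0 min |
| Monday's | 3.0 M | 0.238 M |  | 5.0 min |

| run | time / s | product / % | substrate / % |
|---|---|---|---|
| north-west | 10.0 | 4.3 | 52.8 |
| north-west | 15.0 | 6.4 | 40.7 |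
| north-west | 30.0 | 10.2 | 27.0 |
| north-west | 60.0 | 16.2 | 21.3 |
| north | 10.0 | 17.5 | 41.6 |
| north | 15.0 | 25.5 | 28.6 |
| north | 30.0 | 40.3 | 12.7 |
| north | 60.0 | 58.5 | 7.6 |

(standard deviation of a reading: 0.3 percentage points)

- [product] at the end for Wednesday's, Friday's, Monday's, in this order
- the course of these numbers from the first flask to the last (falls all the way / rises all the way / hardly changes / rises, then falls / falls, then rises)

- the earlier runs were read with a standard deviation of 0.3 percentage points
- reactions considered so far: substrate + coupling partner + by-product -> product + 2 by-product; substrate + coupling partner -> product + by-product; substrate <-> dormant form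
- a step back or a flat step of under half a percent of the largest counts as no turn
- "hardly changes" means that all values lie within two and a half points (for a concentration: within two and a half percent of the largest)
- a step back or a flat step of under half a percent of the largest counts as no turn

A substrate molecule meets a fork: it parks as dormant form or stays free to couple. In the north-west run the missing balance, which is the dormant form, reads 62.8% at 30.0 s and 62.5% at 60.0 s. These two readings are taken to show free and dormant substrate near balance in the north-west run, and the free share f of unconverted substrate reads 25.4% at 60.0 s.

In the north run, the product gain from 30.0 s to 60.0 s, divided by mean free substrate and mean partner, reads as a coefficient κ = 0.180 /M/s. It holds at a by-product level of 0.148 M, since each product brings one by-product. Seen from the partner, the decay is pseudo-first-order in κ times f times unconverted substrate. With Wednesday's product at that same level, the time in which the partner halves, t_C, is 1.66 min.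

The north-west run, with the same substrate charge and less partner, holds 0.0486 M of product at 60.0 s, under its partner charge of 0.16 M. Interpolating by partner charge between the two runs puts Wednesday's at 0.0795 M then. The remaining time is 2.41 half-lives, which leaves 0.0299 M of partner. This reckoning therefore ends Wednesday's at 0.208 M, below the ceiling.

The forecast gives 0.19 M, 0.238 M and 0.238 M, course rises all the way, holding that “free substrate stays plentiful, so the partner is used up within about two minutes or less” at the higher charges, and its first value lies below this reckoning.

The flasks give 0.208 M, 0.238 M and 0.238 M, course rises all the way.

    substrate + coupling partner + by-product → product + 2 by-product (k = 1.07 /M²/s)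
    substrate + coupling partner → product + by-product (k = 0.0346 /M/s)
    substrate ⇌ dormant form (K = 2.60, k = 0.0694 /s)

In Wednesday's flask, substrate and dormant form relax with a half-life of 0.120 min, shorter than the 2.1 min half-life of the partner by the by-product-assisted step at 1.70 min; that step then uses partner 3.8 times as fast as the step without by-product, so the two together give a half-life of 1.63 min, t_C being 1.66 min, and 13% of the partner charge remains at 5.00 min. For Friday's flask, t_C at the same by-product level comes to 0.296 min, shorter than Wednesday's, and its partner stands at 0.0119% of its charge at 2.50 min.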